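**Plan**

- Retrosynthesis: the C1'=C2' alkene of the dienyl chain is cut first (aldehyde on C3 plus an allylic sulfone). The C7 ketone and the C3 formyl group are then traced back to CH2 and CH3. The pyridine ring is cut at C7a–C1 and C4a–C4 into a ring B enamine and 5-methyl-1,2,4-triazine. The C6–OMe bond goes back to an epoxide.
- Forward: the cyclopentane (ring B) is built up from 3-methylcyclopent-2-en-1-one, the pyridine ring is annulated onto it in one operation, and the chain is joined last.
- Enabling feature (cyclopenta[c]pyridine numbering C1, N2, C3, C4, C4a, C5, C6, C7, C7a): the fusion atoms C4a and C7a are the carbonyl carbon and the only α-methylene of the ring B ketone. The other α-position, C5, is fully substituted, so one enamine and one annulation sense are possible.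
- Stereochemistry: a CBS reduction sets a carbinol that steers a cis epoxidation (C5 and C6) and is then oxidised away. Methanolysis with inversion at C6 puts OMe trans to OH.
- The side-chain (S)-centre comes from (S)-2-methylbutan-1-ol. The E-alkenes come from a stabilised Wittig reaction and the Julia–Kocienski step.

Key step: step 10

Remark: core positions are numbered as in cyclopenta[c]pyridine throughout; the monocyclic and oxabicyclic intermediates carry their own locants.

**Route**

Step 1
Reactants: 1 3-methylcyclopent-2-en-1-one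
Product: 2 2-iodo-3-methylcyclopent-2-en-1-one
Conditions: I2, pyridine, CH2Cl2, 0 °C → rt
Reagents that add atoms: iodine, II
Why: α-Iodination of an enone by the iodine–pyridine method (conjugate addition of pyridine, iodination of the enolate, elimination of pyridine) should place iodine on C2 only.

Step 2
Reactants: 2 2-iodo-3-methylcyclopent-2-en-1-one
Product: 3 (1R)-2-iodo-3-methylcyclopent-2-en-1-ol
Conditions: (S)-2-methyl-CBS-oxazaborolidine (0.2 equiv), BH3·SMe2, THF, −20 °C
Reagents that add atoms: none
Why: Corey–Bakshi–Shibata reduction of an α-iodo enone, a substrate class that reduces 1,2 with high enantioselectivity: the iodoalkenyl arm acts as the large group, so the (S)-catalyst should deliver hydride to the face that gives the (R)-carbinol.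

Step 3
Reactants: 3 (1R)-2-iodo-3-methylcyclopent-2-en-1-ol
Product: 4 methyl (5R)-5-hydroxy-2-methylcyclopent-1-ene-1-carboxylate
Conditions: CO (1 atm), PdCl2(PPh3)2 (cat.), Et3N, MeOH/DMF, 60 °C
Reagents that add atoms: carbon monoxide, [C-]#[O+]; methanol, CO
Why: Palladium-catalysed alkoxycarbonylation of an alkenyl iodide (oxidative addition to zerovalent palladium formed in situ, CO insertion, methanolysis of the acylpalladium) replaces iodine by CO2Me without touching the carbinol centre.

Step 4
Reactants: 4 methyl (5R)-5-hydroxy-2-methylcyclopent-1-ene-1-carboxylate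
Product: 5 methyl (1R,2R,5S)-2-hydroxy-5-methyl-6-oxabicyclo[3.1.0]hexane-1-carboxylate
Conditions: t-BuOOH (decane), VO(acac)2 (cat.), PhMe, 0 → 40 °C
Reagents that add atoms: tert-butyl hydroperoxide, CC(C)(C)OO
Why: Hydroxyl-directed vanadium-catalysed epoxidation of a cyclic allylic alcohol: the vanadate ester of the hydroxyl delivers oxygen within the complex to the alkene face cis to it, which sets both epoxide carbons from the carbinol centre, and the two alkyl groups of the tetrasubstituted alkene should offset the deactivation by the ester.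

Step 5
Reactants: 5 methyl (1R,2R,5S)-2-hydroxy-5-methyl-6-oxabicyclo[3.1.0]hexane-1-carboxylate
Product: 6 methyl (1S,5S)-5-methyl-2-oxo-6-oxabicyclo[3.1.0]hexane-1-carboxylate
Conditions: Dess–Martin periodinane, CH2Cl2, 0 °C → rt
Reagents that add atoms: none
Why: Dess–Martin oxidation converts the secondary alcohol into the ketone under near-neutral conditions that spare the epoxide; the relay carbinol centre is removed, and the descriptor at C1 changes only because the priorities change.

Step 6
Reactants: 6 methyl (1S,5S)-5-methyl-2-oxo-6-oxabicyclo[3.1.0]hexane-1-carboxylate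
Product: 7 methyl (1S,2R)-1-hydroxy-2-methoxy-2-methyl-5-oxocyclopentane-1-carboxylate
Conditions: camphorsulfonic acid (cat.), MeOH, 0 °C → rt; aqueous work-up
Reagents that add atoms: methanol, CO
Why: Acid-catalysed epoxide methanolysis, as with 1-methylcyclopentene oxide: methanol opens the protonated epoxide at the methyl-bearing tertiary carbon, the one not flanked by two carbonyl groups, from the face opposite to the oxygen, so this carbon is inverted (OMe trans to OH) while the carbinol carbon keeps its C–O bond.

Step 7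
Reactants: 7 methyl (1S,2R)-1-hydroxy-2-methoxy-2-methyl-5-oxocyclopentane-1-carboxylate
Product: 8 methyl (1S,2R)-2-methoxy-2-methyl-5-oxo-1-[(triethylsilyl)oxy]cyclopentane-1-carboxylate
Conditions: Et3SiOTf, 2,6-lutidine, CH2Cl2, −78 → 0 °C
Reagents that add atoms: triethylsilyl trifluoromethanesulfonate, CC[Si](CC)(CC)OS(=O)(=O)C(F)(F)F
Why: Silyl triflate with a hindered base silylates even a congested tertiary alcohol; the ether blocks α-ketol rearrangement in the amine steps and retro-aldol cleavage once the C7 ketone is present.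

Step 8
Reactants: 8 methyl (1S,2R)-2-methoxy-2-methyl-5-oxo-1-[(triethylsilyl)oxy]cyclopentane-1-carboxylate
Product: 9 methyl (1R,2R)-2-methoxy-2-methyl-5-(pyrrolidin-1-yl)-1-[(triethylsilyl)oxy]cyclopent-4-ene-1-carboxylate
Conditions: pyrrolidine (5 equiv), 4 Å MS, PhMe, 50 °C; concentrated and used crude
Reagents that add atoms: pyrrolidine, C1CCNC1
Why: Stork enamine condensation of a cyclopentanone: C1 carries no hydrogen, so the double bond can only form towards C4, and the hindered tertiary ester and the silyl ether are not expected to react with the amine at this temperature.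

Step 9
Reactants: 10 formamidine acetate; 11 pyruvaldehyde (2-oxopropanal, 40% aqueous)
Product: 13 5-methyl-1,2,4-triazine, via formamidrazone acetate 12 (not isolated)
Conditions: N2H4·H2O, MeOH, −10 °C; then 11, 0 °C → rt
Reagents that add atoms: hydrazine (as the hydrate), NN
Why: Amidrazone–1,2-dicarbonyl condensation: hydrazine displaces ammonia from the amidine, and the amidrazone then condenses through its hydrazine nitrogen with the aldehyde and through its amidine nitrogen with the ketone, which should place the methyl group on C5.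

Step 10
Reactants: 9 methyl (1R,2R)-2-methoxy-2-methyl-5-(pyrrolidin-1-yl)-1-[(triethylsilyl)oxy]cyclopent-4-ene-1-carboxylate; 13 5-methyl-1,2,4-triazine
Product: 16 methyl (5R,6R)-6-methoxy-3,6-dimethyl-5-[(triethylsilyl)oxy]-6,7-dihydro-5H-cyclopenta[c]pyridine-5-carboxylate, via triazabicyclooctadiene cycloadduct 14 (not isolated), via pyrrolidinyl dihydropyridine 15 (not isolated)
Conditions: 1,4-dioxane, 4 Å MS, 90 °C (sealed tube)
Reagents that add atoms: none
Why: The electron-rich enamine and the electron-poor triazine combine in an inverse-electron-demand [4+2] cycloaddition across triazine C3 and C6, which forms the C7a–C1 and C4a–C4 bonds; bridged adduct 14 then loses dinitrogen by retro-[4+2] to dihydropyridine 15, and elimination of pyrrolidine aromatises the ring. The closest known reaction type is the Boger pyridine synthesis from 1,2,4-triazines and pyrrolidine enamines of cyclopentanones, which gives cyclopenta[c]pyridines. The pyridine ring is closed by this intermolecular cycloaddition–cycloreversion, four ring atoms (C1, N2, C3, C4) coming ready-made from the triazine and two (C4a, C7a) from the enamine. No new stereocentre survives, since the sp3 centres formed at C4a and C7a are erased on aromatisation, and the quaternary C5 and C6 centres have no acidic hydrogen and cannot epimerise. The step needs one regiochemistry (methyl on C3, the C7 methylene on the C1 side): it is secured by the polarity match of the nucleophilic enamine β-carbon (future C7a) with triazine C3, the most electrophilic carbon between two nitrogens, reinforced by the electron-releasing methyl group next to C6, and by the fact that ketone 8 can give only this one enamine.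

Step 11
Reactants: 16 methyl (5R,6R)-6-methoxy-3,6-dimethyl-5-[(triethylsilyl)oxy]-6,7-dihydro-5H-cyclopenta[c]pyridine-5-carboxylate
Product: 17 methyl (5R,6S)-6-methoxy-3,6-dimethyl-7-oxo-5-[(triethylsilyl)oxy]-6,7-dihydro-5H-cyclopenta[c]pyridine-5-carboxylate
Conditions: t-BuOOH (70% aq.), Mn(OTf)2 (cat.), t-BuOH/H2O, 40 °C
Reagents that add atoms: tert-butyl hydroperoxide, CC(C)(C)OO
Why: Radical benzylic C–H oxidation with a hydroperoxide, a reaction type known for the ring methylene on a pyridine β-carbon in cyclopentenopyridines: the electrophilic tert-butoxyl and tert-butylperoxyl radicals should abstract the secondary C7 hydrogen in preference to the primary hydrogens of the α-methyl group, and the C7 peroxide collapses to a ketone that cannot enolise.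

Step 12
Reactants: 17 methyl (5R,6S)-6-methoxy-3,6-dimethyl-7-oxo-5-[(triethylsilyl)oxy]-6,7-dihydro-5H-cyclopenta[c]pyridine-5-carboxylate
Product: 18 methyl (5R,6S)-3-formyl-6-methoxy-6-methyl-7-oxo-5-[(triethylsilyl)oxy]-6,7-dihydro-5H-cyclopenta[c]pyridine-5-carboxylate
Conditions: SeO2, 1,4-dioxane, 90 °C
Reagents that add atoms: selenium dioxide, O=[Se]=O
Why: Riley oxidation of a 2-methylpyridine: only a methyl group α or γ to the ring nitrogen reacts through its enamine tautomer, the C3 methyl is the one such group here and is further acidified by the para acyl group, and in dry dioxane the aldehyde should resist further oxidation.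

Step 13
Reactants: 19 (S)-2-methylbutan-1-ol
Product: 21 ethyl (2E,4S)-2,4-dimethylhex-2-enoate, via (S)-2-methylbutanal 20 (not isolated)
Conditions: PhI(OAc)2, TEMPO (cat.), CH2Cl2, rt; then Ph3P=C(Me)CO2Et, rt → 40 °C
Reagents that add atoms: ethyl 2-(triphenylphosphoranylidene)propanoate, CCOC(=O)C(C)=P(c1ccccc1)(c1ccccc1)c1ccccc1
Why: One-flask oxoammonium (TEMPO) oxidation and Wittig olefination: the volatile, epimerisable aldehyde is formed under non-basic conditions and trapped at once by the stabilised ylide, which should give the E-trisubstituted enoate and carries the (S)-centre over unchanged from the starting alcohol.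

Step 14
Reactants: 21 ethyl (2E,4S)-2,4-dimethylhex-2-enoate
Product: 22 (2E,4S)-2,4-dimethylhex-2-en-1-ol
Conditions: i-Bu2AlH, CH2Cl2, −78 °C
Reagents that add atoms: none
Why: 1,2-Reduction of an enoate by i-Bu2AlH gives the allylic alcohol without touching the alkene geometry or the stereocentre.

Step 15
Reactants: 22 (2E,4S)-2,4-dimethylhex-2-en-1-ol
Product: 23 5-{[(2E,4S)-2,4-dimethylhex-2-en-1-yl]sulfanyl}-1-phenyl-1H-tetrazole
Conditions: 1-phenyl-1H-tetrazole-5-thiol, PPh3, DIAD, THF, 0 °C → rt
Reagents that add atoms: 1-phenyl-1H-tetrazole-5-thiol, Sc1nnnn1-c1ccccc1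
Why: Mitsunobu thioetherification: the acidic thiol displaces the activated primary allylic oxygen by direct SN2 substitution, so the alkene stays in place and stays E.

Step 16
Reactants: 23 5-{[(2E,4S)-2,4-dimethylhex-2-en-1-yl]sulfanyl}-1-phenyl-1H-tetrazole
Product: 24 5-{[(2E,4S)-2,4-dimethylhex-2-en-1-yl]sulfonyl}-1-phenyl-1H-tetrazole
Conditions: H2O2 (30% aq.), (NH4)6Mo7O24·4H2O (cat.), EtOH, 0 °C → rt
Reagents that add atoms: hydrogen peroxide, OO
Why: Molybdate-catalysed peroxide oxidation takes the sulfide through the sulfoxide to the sulfone and is selective for sulfur over a trisubstituted alkene, which a peracid would not be.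

Step 17
Reactants: 18 methyl (5R,6S)-3-formyl-6-methoxy-6-methyl-7-oxo-5-[(triethylsilyl)oxy]-6,7-dihydro-5H-cyclopenta[c]pyridine-5-carboxylate; 24 5-{[(2E,4S)-2,4-dimethylhex-2-en-1-yl]sulfonyl}-1-phenyl-1H-tetrazole
Product: 25 methyl (5R,6S)-3-[(1E,3E,5S)-3,5-dimethylhepta-1,3-dien-1-yl]-6-methoxy-6-methyl-7-oxo-5-[(triethylsilyl)oxy]-6,7-dihydro-5H-cyclopenta[c]pyridine-5-carboxylate
Conditions: KN(SiMe3)2, DME, −60 °C → rt (base added to 18 + 24)
Reagents that add atoms: none
Why: Julia–Kocienski olefination: the metallated phenyltetrazolyl sulfone adds to the aldehyde, and Smiles rearrangement with loss of SO2 and the tetrazolone gives the alkene, expected E with the potassium base in DME for an aromatic aldehyde, while the hindered, non-enolisable C7 ketone and the tertiary ester are far less electrophilic than the pyridine-2-carbaldehyde and no stereocentre is acidic.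

Step 18
Reactants: 25 methyl (5R,6S)-3-[(1E,3E,5S)-3,5-dimethylhepta-1,3-dien-1-yl]-6-methoxy-6-methyl-7-oxo-5-[(triethylsilyl)oxy]-6,7-dihydro-5H-cyclopenta[c]pyridine-5-carboxylate
Product: 26 methyl (5R,6S)-3-[(1E,3E,5S)-3,5-dimethylhepta-1,3-dien-1-yl]-5-hydroxy-6-methoxy-6-methyl-7-oxo-6,7-dihydro-5H-cyclopenta[c]pyridine-5-carboxylate
Conditions: HF·pyridine, THF, 0 °C → rt
Reagents that add atoms: none
Why: Fluoride cleavage of the silyl ether under acidic conditions frees the tertiary alcohol without forming an alkoxide, which avoids retro-aldol opening of the β-hydroxy ketone; the diene, the ketone and the ester are inert to it.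

**Compound list**

1 | 3-methylcyclopent-2-en-1-one | CC1=CC(=O)CC1 | starting material
2 | 2-iodo-3-methylcyclopent-2-en-1-one | CC1=C(I)C(=O)CC1 | intermediate
3 | (1R)-2-iodo-3-methylcyclopent-2-en-1-ol | IC1=C(C)CC[C@H]1O | intermediate
4 | methyl (5R)-5-hydroxy-2-methylcyclopent-1-ene-1-carboxylate | COC(=O)C1=C(C)CC[C@H]1O | intermediate
5 | methyl (1R,2R,5S)-2-hydroxy-5-methyl-6-oxabicyclo[3.1.0]hexane-1-carboxylate | COC(=O)[C@]12O[C@@]1(C)CC[C@H]2O | intermediate
6 | methyl (1S,5S)-5-methyl-2-oxo-6-oxabicyclo[3.1.0]hexane-1-carboxylate | COC(=O)[C@]12O[C@@]1(C)CCC2=O | intermediate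
7 | methyl (1S,2R)-1-hydroxy-2-methoxy-2-methyl-5-oxocyclopentane-1-carboxylate | O=C1CC[C@@](C)(OC)[C@@]1(O)C(=O)OC | intermediate
8 | methyl (1S,2R)-2-methoxy-2-methyl-5-oxo-1-[(triethylsilyl)oxy]cyclopentane-1-carboxylate | O=C1CC[C@@](C)(OC)[C@@]1(O[Si](CC)(CC)CC)C(=O)OC | intermediate
9 | methyl (1R,2R)-2-methoxy-2-methyl-5-(pyrrolidin-1-yl)-1-[(triethylsilyl)oxy]cyclopent-4-ene-1-carboxylate | C1CCN(C1)C2=CC[C@@](C)(OC)[C@@]2(O[Si](CC)(CC)CC)C(=O)OC | intermediate
10 | formamidine acetate | CC(=O)O.NC=N | starting material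
11 | pyruvaldehyde (2-oxopropanal) | CC(=O)C=O | starting material
12 | formamidrazone acetate (formimidohydrazide acetate) | NN=CN.CC(=O)O | intermediate
13 | 5-methyl-1,2,4-triazine | Cc1cnncn1 | intermediate
14 | bridged [4+2] adduct of 9 and 13 (2,3,5-triazabicyclo[2.2.2]octa-2,5-diene with the cyclopentane fused at the saturated bridge; C5 and C6 as in 9, new centres transient) | CC1=NC2N=NC1C3(N4CCCC4)C2C[C@@](C)(OC)[C@@]3(O[Si](CC)(CC)CC)C(=O)OC | intermediate
15 | methyl (5R,6R)-6-methoxy-3,6-dimethyl-4a-(pyrrolidin-1-yl)-5-[(triethylsilyl)oxy]-4a,6,7,7a-tetrahydro-5H-cyclopenta[c]pyridine-5-carboxylate (C4a and C7a transient) | CC1=CC2(N3CCCC3)C(C=N1)C[C@@](C)(OC)[C@@]2(O[Si](CC)(CC)CC)C(=O)OC | intermediate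
16 | methyl (5R,6R)-6-methoxy-3,6-dimethyl-5-[(triethylsilyl)oxy]-6,7-dihydro-5H-cyclopenta[c]pyridine-5-carboxylate | Cc1cc2c(cn1)C[C@@](C)(OC)[C@@]2(O[Si](CC)(CC)CC)C(=O)OC | intermediate
17 | methyl (5R,6S)-6-methoxy-3,6-dimethyl-7-oxo-5-[(triethylsilyl)oxy]-6,7-dihydro-5H-cyclopenta[c]pyridine-5-carboxylate | Cc1cc2c(cn1)C(=O)[C@@](C)(OC)[C@@]2(O[Si](CC)(CC)CC)C(=O)OC | intermediate
18 | methyl (5R,6S)-3-formyl-6-methoxy-6-methyl-7-oxo-5-[(triethylsilyl)oxy]-6,7-dihydro-5H-cyclopenta[c]pyridine-5-carboxylate | O=Cc1cc2c(cn1)C(=O)[C@@](C)(OC)[C@@]2(O[Si](CC)(CC)CC)C(=O)OC | intermediate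
19 | (S)-2-methylbutan-1-ol | CC[C@H](C)CO | starting material
20 | (S)-2-methylbutanal | CC[C@H](C)C=O | intermediate
21 | ethyl (2E,4S)-2,4-dimethylhex-2-enoate | CC[C@H](C)/C=C(\C)C(=O)OCC | intermediate
22 | (2E,4S)-2,4-dimethylhex-2-en-1-ol | CC[C@H](C)/C=C(\C)CO | intermediate
23 | 5-{[(2E,4S)-2,4-dimethylhex-2-en-1-yl]sulfanyl}-1-phenyl-1H-tetrazole | CC[C@H](C)/C=C(\C)CSc1nnnn1-c1ccccc1 | intermediate
24 | 5-{[(2E,4S)-2,4-dimethylhex-2-en-1-yl]sulfonyl}-1-phenyl-1H-tetrazole | CC[C@H](C)/C=C(\C)CS(=O)(=O)c1nnnn1-c1ccccc1 | intermediate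
25 | methyl (5R,6S)-3-[(1E,3E,5S)-3,5-dimethylhepta-1,3-dien-1-yl]-6-methoxy-6-methyl-7-oxo-5-[(triethylsilyl)oxy]-6,7-dihydro-5H-cyclopenta[c]pyridine-5-carboxylate | CC[C@H](C)/C=C(C)/C=C/c1cc2c(cn1)C(=O)[C@@](C)(OC)[C@@]2(O[Si](CC)(CC)CC)C(=O)OC | intermediate
26 | methyl (5R,6S)-3-[(1E,3E,5S)-3,5-dimethylhepta-1,3-dien-1-yl]-5-hydroxy-6-methoxy-6-methyl-7-oxo-6,7-dihydro-5H-cyclopenta[c]pyridine-5-carboxylate | CC[C@H](C)/C=C(C)/C=C/c1cc2c(cn1)C(=O)[C@@](C)(OC)[C@@]2(O)C(=O)OC | target

**Count**

Total: 18 steps. Longest linear sequence: 13 steps (steps 1–8, 10–12, 17, 18) from 3-methylcyclopent-2-en-1-one.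

**Steps most likely to fail**

1. Step 10. The cycloaddition may be too slow. Enamine 9 is crowded at the aminated carbon and inductively deactivated by the neighbouring carbon that bears OSiEt3 and CO2Me. The methyl group also lowers the electrophilicity of the triazine, so the enamine may hydrolyse or fragment before it reacts. The fallback sets out from 9 and comes back at 16, and keeps the same two bond formations with a more electron-poor diene. Condensation of the catalogue reagent ethyl 2-amino-2-hydrazonoacetate with pyruvaldehyde 11 gives ethyl 5-methyl-1,2,4-triazine-3-carboxylate F1. The ester makes C3 still more electrophilic, so the enamine β-carbon should again bond there. Reaction with 9 (dioxane, 60 °C) should give 1-ethyl 5-methyl (5R,6R)-6-methoxy-3,6-dimethyl-5-[(triethylsilyl)oxy]-6,7-dihydro-5H-cyclopenta[c]pyridine-1,5-dicarboxylate F2. The unhindered picolinate-type ethyl ester is saponified selectively (LiOH, THF/H2O, 0 °C) to (5R,6R)-6-methoxy-5-(methoxycarbonyl)-3,6-dimethyl-5-[(triethylsilyl)oxy]-6,7-dihydro-5H-cyclopenta[c]pyridine-1-carboxylic acid F3. Protodecarboxylation of this pyridine-2-carboxylic acid (Ag2CO3 cat., AcOH, DMSO, 120 °C) returns 16.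

2. Step 11. Hydrogen abstraction may be divided between the C7 methylene and the C3 methyl group, or the oxidation may stall at the hydroperoxide or alcohol stage. The C7 methylene is neopentyl-like and lies next to the inductively withdrawing C–OMe carbon. The fallback sets out from 16 and comes back at 17. Wohl–Ziegler bromination (NBS, AIBN, PhCF3, 80 °C), in which the more selective bromine atom should take the weaker secondary benzylic hydrogen on the β-position, gives methyl (5R,6S)-7-bromo-6-methoxy-3,6-dimethyl-5-[(triethylsilyl)oxy]-6,7-dihydro-5H-cyclopenta[c]pyridine-5-carboxylate F4 (both C7 epimers). Silver-assisted Kornblum oxidation (AgBF4, DMSO; then Et3N) converts the bromide into ketone 17.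

3. Step 4. Oxygen transfer to the alkene may be too slow because the ester makes it electron-poor, so that oxidation of the allylic alcohol to the enone takes over. The fallback sets out from 4 and comes back at 5, and moves the epoxidation to an electron-rich alkene. Reduction with i-Bu2AlH (CH2Cl2, −78 °C) gives (1R)-2-(hydroxymethyl)-3-methylcyclopent-2-en-1-ol F5. The same hydroxyl-directed conditions (t-BuOOH, VO(acac)2) then epoxidise this ordinary allylic diol cis to the ring hydroxyl to give (1R,2R,5S)-1-(hydroxymethyl)-5-methyl-6-oxabicyclo[3.1.0]hexan-2-ol F6. TEMPO/PhI(OAc)2 in MeCN/H2O oxidises only the primary alcohol, to (1R,2R,5S)-2-hydroxy-5-methyl-6-oxabicyclo[3.1.0]hexane-1-carboxylic acid F7. Me3SiCHN2 in MeOH/PhMe gives ester 5.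

**Further compounds**

F1 | step 10 | ethyl 5-methyl-1,2,4-triazine-3-carboxylate | CCOC(=O)c1nncc(C)n1
F2 | step 10 | 1-ethyl 5-methyl (5R,6R)-6-methoxy-3,6-dimethyl-5-[(triethylsilyl)oxy]-6,7-dihydro-5H-cyclopenta[c]pyridine-1,5-dicarboxylate | CCOC(=O)c1nc(C)cc2c1C[C@@](C)(OC)[C@@]2(O[Si](CC)(CC)CC)C(=O)OC
F3 | step 10 | (5R,6R)-6-methoxy-5-(methoxycarbonyl)-3,6-dimethyl-5-[(triethylsilyl)oxy]-6,7-dihydro-5H-cyclopenta[c]pyridine-1-carboxylic acid | OC(=O)c1nc(C)cc2c1C[C@@](C)(OC)[C@@]2(O[Si](CC)(CC)CC)C(=O)OC
F4 | step 11 | methyl (5R,6S)-7-bromo-6-methoxy-3,6-dimethyl-5-[(triethylsilyl)oxy]-6,7-dihydro-5H-cyclopenta[c]pyridine-5-carboxylate | Cc1cc2c(cn1)C(Br)[C@@](C)(OC)[C@@]2(O[Si](CC)(CC)CC)C(=O)OC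
F5 | step 4 | (1R)-2-(hydroxymethyl)-3-methylcyclopent-2-en-1-ol | OCC1=C(C)CC[C@H]1O
F6 | step 4 | (1R,2R,5S)-1-(hydroxymethyl)-5-methyl-6-oxabicyclo[3.1.0]hexan-2-ol | OC[C@]12O[C@@]1(C)CC[C@H]2O
F7 | step 4 | (1R,2R,5S)-2-hydroxy-5-methyl-6-oxabicyclo[3.1.0]hexane-1-carboxylic acid | OC(=O)[C@]12O[C@@]1(C)CC[C@H]2O
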